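The upper flavan unit is disconnected at the O1–C8a aryl ether bond of its pyran ring (ring C), with O1 read as the oxygen of an aryl ketone. The key step closes ring C by copper-catalysed intramolecular O-arylation of that ketone's enolate onto C8a of ring A, which carries bromine between C4a and the C8 oxygen; this exploits the 1,5-relationship of O1 and C8a through C2–C3–C4–C4a. The precursor is an open-chain β,β-diaryl ketone whose C4 already bears the complete lower flavan-3,4-diol unit (via its C6). The resulting 2,4-diaryl-4H-chromene enol ether is then hydroborated anti to the C4 aryl group, setting C2 and C3.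

Key step: step 13

Remark: flavan numbering is used for both units ("upper" = unit joined through C4, "lower" = unit joined through C6), and 2-bromo-3,4-dihydroxybenzaldehyde (13) is taken as a catalogue compound.

Step 1
Reactants: 1 2',3',4'-trihydroxyacetophenone
Product: 2 1-[3,4-bis(benzyloxy)-2-hydroxyphenyl]ethan-1-one
Conditions: BnBr (2.1 equiv), K2CO3, acetone, reflux
Reagents that add atoms: benzyl bromide, BrCc1ccccc1
Why: Williamson etherification should spare the 2'-OH, which is hydrogen-bonded to the ketone and is the least nucleophilic of the three phenols.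

Step 2
Reactants: 2 1-[3,4-bis(benzyloxy)-2-hydroxyphenyl]ethan-1-one
Product: 3 1-[3,4-bis(benzyloxy)-5-bromo-2-hydroxyphenyl]ethan-1-one
Conditions: NBS, MeCN, 0 °C → rt
Reagents that add atoms: N-bromosuccinimide, O=C1CCC(=O)N1Br
Why: Electrophilic aromatic bromination should go to C5', which is para to the free phenol and ortho to OBn, whereas C6' is ortho to the acyl group and meta to the phenol.

Step 3
Reactants: 3 1-[3,4-bis(benzyloxy)-5-bromo-2-hydroxyphenyl]ethan-1-one
Product: 4 1-[3,4-bis(benzyloxy)-5-bromo-2-(methoxymethoxy)phenyl]ethan-1-one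
Conditions: NaH, MOMCl, DMF, 0 °C → rt
Reagents that add atoms: chloromethyl methyl ether, COCCl
Why: O-alkylation of the sodium phenoxide masks the phenol so that it cannot add to the enone or divert the basic peroxide epoxidation of step 5.

Step 4
Reactants: 4 1-[3,4-bis(benzyloxy)-5-bromo-2-(methoxymethoxy)phenyl]ethan-1-one; 5 4-(benzyloxy)benzaldehyde
Product: 6 (E)-1-[3,4-bis(benzyloxy)-5-bromo-2-(methoxymethoxy)phenyl]-3-[4-(benzyloxy)phenyl]prop-2-en-1-one
Conditions: KOH (aq), EtOH/THF, rt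
Reagents that add atoms: none
Why: Claisen–Schmidt condensation of the methyl ketone with the non-enolisable aldehyde (aldol addition, then E1cB dehydration) should give the E-enone.

Step 5
Reactants: 6 (E)-chalcone
Product: 7 [3,4-bis(benzyloxy)-5-bromo-2-(methoxymethoxy)phenyl][(2R,3S)-3-[4-(benzyloxy)phenyl]oxiran-2-yl]methanone (trans-epoxide)
Conditions: poly-L-leucine, urea·H2O2, DBU, THF, rt
Reagents that add atoms: hydrogen peroxide (as urea adduct), OO
Why: Juliá–Colonna epoxidation, in which hydroperoxide adds to the enone bound to the helical poly-L-leucine, should give the trans-(2R,3S) epoxide (Cα R, Cβ S) under catalyst control.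

Step 6
Reactants: 7 MOM-protected (2R,3S)-epoxy ketone
Product: 9 (2R,3R)-7,8-bis(benzyloxy)-2-[4-(benzyloxy)phenyl]-6-bromo-3-hydroxychroman-4-one, via free 2'-phenol epoxy ketone 8 (not isolated)
Conditions: conc. HCl (cat.), MeOH/THF, 55 °C
Reagents that add atoms: none
Why: Acid removes the MOM acetal and the freed phenol opens the protonated epoxide at the p-alkoxybenzylic carbon (6-endo, inversion at C2), while C3 keeps the epoxide Cα configuration, so the 2,3-trans dihydroflavonol should result.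

Step 7
Reactants: 9 (2R,3R)-dihydroflavonol
Product: 10 (2R,3S,4R)-7,8-bis(benzyloxy)-2-[4-(benzyloxy)phenyl]-6-bromochromane-3,4-diol (2,3-trans-3,4-trans)
Conditions: NaBH4, MeOH/THF, 0 °C
Reagents that add atoms: none
Why: Hydride should attack the C4 ketone pseudo-axially, giving the equatorial 4-OH trans to 3-OH and cis to the 2-aryl group, as is usual for borohydride reduction of trans-dihydroflavonols.

Step 8
Reactants: 10 (2R,3S,4R)-flavan-3,4-diol
Product: 11 (2R,3R,4R)-7,8-bis(benzyloxy)-2-[4-(benzyloxy)phenyl]-6-bromo-3,4-bis(tert-butyldimethylsilyloxy)chromane (same spatial arrangement; the C3 descriptor changes by priority only)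
Conditions: TBSOTf, 2,6-lutidine, CH2Cl2, −78 → 0 °C
Reagents that add atoms: tert-butyldimethylsilyl trifluoromethanesulfonate, CC(C)(C)[Si](C)(C)OS(=O)(=O)C(F)(F)F
Why: Silylation under buffered, cold conditions caps both secondary alcohols, including the ionisable benzylic C4–OH, without touching a stereocentre.

Step 9
Reactants: 11 bis-TBS aryl bromide
Product: 12 2-[(2R,3R,4R)-7,8-bis(benzyloxy)-2-[4-(benzyloxy)phenyl]-3,4-bis(tert-butyldimethylsilyloxy)chroman-6-yl]-4,4,5,5-tetramethyl-1,3,2-dioxaborolane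
Conditions: B2pin2, PdCl2(dppf) (5 mol %), KOAc, 1,4-dioxane, 90 °C
Reagents that add atoms: bis(pinacolato)diboron, CC1(C)OB(OC1(C)C)B1OC(C)(C)C(C)(C)O1
Why: Miyaura borylation (oxidative addition of the C6–Br bond, acetate-assisted transmetalation, reductive elimination) installs boron at C6 with no stereocentre involved.

Step 10
Reactants: 13 2-bromo-3,4-dihydroxybenzaldehyde
Product: 14 3,4-bis(benzyloxy)-2-bromobenzaldehyde
Conditions: BnBr (2.4 equiv), K2CO3, DMF, rt → 60 °C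
Reagents that add atoms: benzyl bromide, BrCc1ccccc1
Why: Williamson etherification of both phenols is straightforward.

Step 11
Reactants: 14 3,4-bis(benzyloxy)-2-bromobenzaldehyde; 15 1-[4-(benzyloxy)phenyl]ethan-1-one
Product: 16 (E)-3-[3,4-bis(benzyloxy)-2-bromophenyl]-1-[4-(benzyloxy)phenyl]prop-2-en-1-one
Conditions: NaOH (aq), EtOH/THF, rt
Reagents that add atoms: none
Why: Claisen–Schmidt condensation should give the E-chalcone that carries the future ring A (with Br at the future C8a) on the β-carbon and the future ring B on the carbonyl.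

Step 12
Reactants: 12 lower-unit pinacol boronate; 16 (E)-chalcone (slight excess)
Product: 17 (3S)-3-[3,4-bis(benzyloxy)-2-bromophenyl]-1-[4-(benzyloxy)phenyl]-3-[(2R,3R,4R)-7,8-bis(benzyloxy)-2-[4-(benzyloxy)phenyl]-3,4-bis(tert-butyldimethylsilyloxy)chroman-6-yl]propan-1-one
Conditions: [RhCl(C2H4)2]2 (2.5 mol %), (R)-BINAP (6 mol %), KOH (0.5 equiv), 1,4-dioxane/H2O 10:1, 60 °C
Reagents that add atoms: none
Why: In this Hayashi–Miyaura conjugate addition the arylrhodium formed by transmetalation inserts the E-enone and the oxa-π-allyl is hydrolysed; by the established facial model for E-enones (R)-BINAP should deliver the lower-unit aryl to the Re face of the β-carbon (priorities bromoaryl > Cα > H) and so set the 3S centre (future C4 of the upper unit) under catalyst control, the sense to be confirmed on a model with the ligand antipode in reserve.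

Step 13
Reactants: 17 (3S)-β,β-diaryl ketone
Product: 18 (4R)-7,8-bis(benzyloxy)-2-[4-(benzyloxy)phenyl]-4-[(2R,3R,4R)-7,8-bis(benzyloxy)-2-[4-(benzyloxy)phenyl]-3,4-bis(tert-butyldimethylsilyloxy)chroman-6-yl]-4H-chromene
Conditions: CuI (20 mol %), 1,10-phenanthroline (40 mol %), Cs2CO3, DMF, 100 °C, argon
Reagents that add atoms: none
Why: Cs2CO3 generates the Z-enolate at the only enolisable position (the C3 methylene), the oxygen-bound copper enolate inserts into the C8a–Br bond of ring A through a seven-membered chelate, and C–O reductive elimination releases the enol ether (Ullmann-type coupling). The closest known reaction type is the copper-catalysed intramolecular O-arylation of ketone enolates with ortho-haloarenes that is used to make benzofurans and 4H-chromenes. Ring C (O1, C2, C3, C4, C4a, C8a) closes in a formally 6-exo-trig ipso-substitution at C8a. No stereocentre is formed: C4, set in step 12, is not α to the carbonyl and is carried through unchanged, while the new C2=C3 enol ether is what allows step 14 to set C2 and C3 from C4. The step needs O- over C-arylation and attack by the enolate only, which the substrate secures because C-arylation would require a four-membered ring and all other oxygens are capped; copper is preferred to palladium because an arylpalladium species at C8a could instead arylate C5–H of the neighbouring lower-unit arene to give a fluorene.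

Step 14
Reactants: 18 (4R)-2,4-diaryl-4H-chromene
Product: 20 (2S,3R,4R)-7,8-bis(benzyloxy)-2-[4-(benzyloxy)phenyl]-4-[(2R,3R,4R)-7,8-bis(benzyloxy)-2-[4-(benzyloxy)phenyl]-3,4-bis(tert-butyldimethylsilyloxy)chroman-6-yl]chroman-3-ol, via C3-alkylborane 19 (not isolated)
Conditions: BH3·SMe2, THF, 0 °C → rt; then NaOH (aq), H2O2, 0 °C
Reagents that add atoms: borane–dimethyl sulfide, C[S+](C)[BH3-]; hydrogen peroxide, OO
Why: Hydroboration–oxidation of the enol ether should place boron at C3 (β to O1 and to the 2-aryl group) and hydrogen at C2 in a syn addition from the face opposite the C4 aryl group, and oxidation with retention then gives 3-OH trans to both aryl groups (2,3-trans-3,4-trans, 2,4-cis), so C2 and C3 are set by substrate control from C4.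

Step 15
Reactants: 20 bis-TBS hexabenzyl 3-ol
Product: 21 (2R,3S,4R)-7,8-bis(benzyloxy)-2-[4-(benzyloxy)phenyl]-6-[(2S,3R,4R)-7,8-bis(benzyloxy)-2-[4-(benzyloxy)phenyl]-3-hydroxychroman-4-yl]chromane-3,4-diol
Conditions: TBAF, THF, rt → 40 °C
Reagents that add atoms: none
Why: Fluoride cleaves both Si–O bonds under non-acidic conditions, so the benzylic C4–O bond of the lower unit is not ionised and no stereocentre is affected.

Step 16
Reactants: 21 hexabenzyl triol
Product: 22 (2R,3S,4R)-2-(4-hydroxyphenyl)-6-[(2S,3R,4S)-3,7,8-trihydroxy-2-(4-hydroxyphenyl)chroman-4-yl]chromane-3,4,7,8-tetrol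
Conditions: H2 (1 atm), 10% Pd/C, THF/MeOH, rt, neutral, stopped at full debenzylation
Reagents that add atoms: none
Why: Hydrogenolysis of the six aryl benzyl ethers should be much faster under neutral conditions than cleavage of the free secondary benzylic C4–OH or of the cyclic C2–O1 ethers, as in the debenzylation of phenolic benzylic alcohols generally.

Compound list
1 | 2',3',4'-trihydroxyacetophenone | CC(=O)c1ccc(O)c(O)c1O | starting material
2 | 1-[3,4-bis(benzyloxy)-2-hydroxyphenyl]ethan-1-one | CC(=O)c1ccc(OCc2ccccc2)c(OCc2ccccc2)c1O | intermediate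
3 | 1-[3,4-bis(benzyloxy)-5-bromo-2-hydroxyphenyl]ethan-1-one | CC(=O)c1cc(Br)c(OCc2ccccc2)c(OCc2ccccc2)c1O | intermediate
4 | 1-[3,4-bis(benzyloxy)-5-bromo-2-(methoxymethoxy)phenyl]ethan-1-one | CC(=O)c1cc(Br)c(OCc2ccccc2)c(OCc2ccccc2)c1OCOC | intermediate
5 | 4-(benzyloxy)benzaldehyde | O=Cc1ccc(OCc2ccccc2)cc1 | starting material
6 | (E)-1-[3,4-bis(benzyloxy)-5-bromo-2-(methoxymethoxy)phenyl]-3-[4-(benzyloxy)phenyl]prop-2-en-1-one | O=C(/C=C/c1ccc(OCc2ccccc2)cc1)c1cc(Br)c(OCc2ccccc2)c(OCc2ccccc2)c1OCOC | intermediate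
7 | [3,4-bis(benzyloxy)-5-bromo-2-(methoxymethoxy)phenyl][(2R,3S)-3-[4-(benzyloxy)phenyl]oxiran-2-yl]methanone | O=C([C@@H]1O[C@H]1c1ccc(OCc2ccccc2)cc1)c1cc(Br)c(OCc2ccccc2)c(OCc2ccccc2)c1OCOC | intermediate
8 | [3,4-bis(benzyloxy)-5-bromo-2-hydroxyphenyl][(2R,3S)-3-[4-(benzyloxy)phenyl]oxiran-2-yl]methanone | O=C([C@@H]1O[C@H]1c1ccc(OCc2ccccc2)cc1)c1cc(Br)c(OCc2ccccc2)c(OCc2ccccc2)c1O | intermediate (not isolated)
9 | (2R,3R)-7,8-bis(benzyloxy)-2-[4-(benzyloxy)phenyl]-6-bromo-3-hydroxychroman-4-one | O=C1c2cc(Br)c(OCc3ccccc3)c(OCc3ccccc3)c2O[C@H](c2ccc(OCc3ccccc3)cc2)[C@H]1O | intermediate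
10 | (2R,3S,4R)-7,8-bis(benzyloxy)-2-[4-(benzyloxy)phenyl]-6-bromochromane-3,4-diol | O(Cc1ccccc1)c1ccc(cc1)[C@H]1Oc2c(cc(Br)c(OCc3ccccc3)c2OCc2ccccc2)[C@@H](O)[C@@H]1O | intermediate
11 | (2R,3R,4R)-7,8-bis(benzyloxy)-2-[4-(benzyloxy)phenyl]-6-bromo-3,4-bis(tert-butyldimethylsilyloxy)chromane | O(Cc1ccccc1)c1ccc(cc1)[C@H]1Oc2c(cc(Br)c(OCc3ccccc3)c2OCc2ccccc2)[C@@H](O[Si](C)(C)C(C)(C)C)[C@@H]1O[Si](C)(C)C(C)(C)C | intermediate
12 | 2-[(2R,3R,4R)-7,8-bis(benzyloxy)-2-[4-(benzyloxy)phenyl]-3,4-bis(tert-butyldimethylsilyloxy)chroman-6-yl]-4,4,5,5-tetramethyl-1,3,2-dioxaborolane | O(Cc1ccccc1)c1ccc(cc1)[C@H]1Oc2c(cc(B3OC(C)(C)C(C)(C)O3)c(OCc3ccccc3)c2OCc2ccccc2)[C@@H](O[Si](C)(C)C(C)(C)C)[C@@H]1O[Si](C)(C)C(C)(C)C | intermediate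
13 | 2-bromo-3,4-dihydroxybenzaldehyde | O=Cc1ccc(O)c(O)c1Br | starting material
14 | 3,4-bis(benzyloxy)-2-bromobenzaldehyde | O=Cc1ccc(OCc2ccccc2)c(OCc2ccccc2)c1Br | intermediate
15 | 1-[4-(benzyloxy)phenyl]ethan-1-one | CC(=O)c1ccc(OCc2ccccc2)cc1 | starting material
16 | (E)-3-[3,4-bis(benzyloxy)-2-bromophenyl]-1-[4-(benzyloxy)phenyl]prop-2-en-1-one | O=C(/C=C/c1ccc(OCc2ccccc2)c(OCc2ccccc2)c1Br)c1ccc(OCc2ccccc2)cc1 | intermediate
17 | (3S)-3-[3,4-bis(benzyloxy)-2-bromophenyl]-1-[4-(benzyloxy)phenyl]-3-[(2R,3R,4R)-7,8-bis(benzyloxy)-2-[4-(benzyloxy)phenyl]-3,4-bis(tert-butyldimethylsilyloxy)chroman-6-yl]propan-1-one | O(Cc1ccccc1)c1ccc(cc1)[C@H]1Oc2c(cc([C@H](CC(=O)c3ccc(OCc4ccccc4)cc3)c3ccc(OCc4ccccc4)c(OCc4ccccc4)c3Br)c(OCc3ccccc3)c2OCc2ccccc2)[C@@H](O[Si](C)(C)C(C)(C)C)[C@@H]1O[Si](C)(C)C(C)(C)C | intermediate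
18 | (4R)-7,8-bis(benzyloxy)-2-[4-(benzyloxy)phenyl]-4-[(2R,3R,4R)-7,8-bis(benzyloxy)-2-[4-(benzyloxy)phenyl]-3,4-bis(tert-butyldimethylsilyloxy)chroman-6-yl]-4H-chromene | O(Cc1ccccc1)c1ccc(cc1)[C@H]1Oc2c(cc([C@H]3c4ccc(OCc5ccccc5)c(OCc5ccccc5)c4OC(c4ccc(OCc5ccccc5)cc4)=C3)c(OCc3ccccc3)c2OCc2ccccc2)[C@@H](O[Si](C)(C)C(C)(C)C)[C@@H]1O[Si](C)(C)C(C)(C)C | intermediate
19 | C3-borane of the upper unit (BH2 at C3, trans to both aryl groups) | O(Cc1ccccc1)c1ccc(cc1)[C@H]1Oc2c(cc([C@H]3c4ccc(OCc5ccccc5)c(OCc5ccccc5)c4O[C@@H](c4ccc(OCc5ccccc5)cc4)[C@@H]3B)c(OCc3ccccc3)c2OCc2ccccc2)[C@@H](O[Si](C)(C)C(C)(C)C)[C@@H]1O[Si](C)(C)C(C)(C)C | intermediate (not isolated)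
20 | (2S,3R,4R)-7,8-bis(benzyloxy)-2-[4-(benzyloxy)phenyl]-4-[(2R,3R,4R)-7,8-bis(benzyloxy)-2-[4-(benzyloxy)phenyl]-3,4-bis(tert-butyldimethylsilyloxy)chroman-6-yl]chroman-3-ol | O(Cc1ccccc1)c1ccc(cc1)[C@H]1Oc2c(cc([C@H]3c4ccc(OCc5ccccc5)c(OCc5ccccc5)c4O[C@@H](c4ccc(OCc5ccccc5)cc4)[C@@H]3O)c(OCc3ccccc3)c2OCc2ccccc2)[C@@H](O[Si](C)(C)C(C)(C)C)[C@@H]1O[Si](C)(C)C(C)(C)C | intermediate
21 | (2R,3S,4R)-7,8-bis(benzyloxy)-2-[4-(benzyloxy)phenyl]-6-[(2S,3R,4R)-7,8-bis(benzyloxy)-2-[4-(benzyloxy)phenyl]-3-hydroxychroman-4-yl]chromane-3,4-diol | O(Cc1ccccc1)c1ccc(cc1)[C@H]1Oc2c(cc([C@H]3c4ccc(OCc5ccccc5)c(OCc5ccccc5)c4O[C@@H](c4ccc(OCc5ccccc5)cc4)[C@@H]3O)c(OCc3ccccc3)c2OCc2ccccc2)[C@@H](O)[C@@H]1O | intermediate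
22 | (2R,3S,4R)-2-(4-hydroxyphenyl)-6-[(2S,3R,4S)-3,7,8-trihydroxy-2-(4-hydroxyphenyl)chroman-4-yl]chromane-3,4,7,8-tetrol (both units 2,3-trans-3,4-trans) | Oc1ccc([C@H]2Oc3c(cc([C@H]4c5ccc(O)c(O)c5O[C@@H](c5ccc(O)cc5)[C@@H]4O)c(O)c3O)[C@@H](O)[C@@H]2O)cc1 | target

Total step count: 16. Longest linear sequence: 14 steps (steps 1–9, then 12–16); steps 10–11 form the short second branch.

Steps most likely to fail

1. Step 13 (key step). Oxidative addition at the C8a–Br bond, which is flanked by OBn and the diarylmethyl carbon, may be slow, so that reductive loss of bromine or aldol-type self-condensation of the enolate takes over. The fallback sets out from 17 and comes back at 18; it makes the aryl C–O bond first and then closes ring C by cyclodehydration. Miyaura borylation of 17 (B2pin2, PdCl2(dppf), KOAc, 1,4-dioxane, 90 °C) should give the pinacol boronate ketone F1. Oxidation (NaBO3·4H2O, THF/H2O, rt) with 1,2-migration of the aryl group from boron to oxygen should give the 2-hydroxyaryl ketone F2. PPTS in toluene at reflux with removal of water then closes the lactol and dehydrates it to 18.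

2. Step 12. Transmetalation and insertion between two ortho-substituted partners may be slow, so that protodeboronation of the electron-rich boronate outruns the addition, or discrimination between the two enone faces may be incomplete. The fallback sets out from 14 and 11 and comes back at 17; it replaces catalyst control by auxiliary control.
- Horner–Wadsworth–Emmons olefination of 14 with the known phosphonate (R)-3-[2-(diethoxyphosphoryl)acetyl]-4-phenyloxazolidin-2-one (LiCl, i-Pr2NEt, MeCN) should give the N-enoyl oxazolidinone F3.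
- Bromide 11 is converted with Mg and LiCl in THF into the arylmagnesium bromide F4.
- CuBr·SMe2-mediated conjugate addition of F4 to F3 (THF, −40 → −10 °C) should give the β,β-diaryl imide F5, the aryl group adding anti to the 4-phenyl group of the chelated s-cis imide.
- AlMe3 with MeNH(OMe)·HCl (CH2Cl2, 0 °C → rt) converts F5 into the Weinreb amide F6.
- Addition of 4-(benzyloxy)phenylmagnesium bromide (THF, 0 °C) to F6 gives 17.

3. Step 14. The C3 borane has boron anti-periplanar to the aryloxy oxygen O1, so β-alkoxy elimination could open ring C before oxidation, and facial discrimination by the C4 aryl group could be incomplete. The fallback sets out from 18 and comes back at 20; it replaces hydroboration by epoxidation and reductive opening. Dimethyldioxirane (acetone/CH2Cl2, −78 °C) should epoxidise the enol ether anti to the C4 aryl group to give the 2,3-epoxide F7. Without isolation, i-Bu2AlH (CH2Cl2, −78 °C) should cleave the C2–O bond to the 2-aryl oxocarbenium ion and deliver hydride from the aluminium bound to O3, on the O3 face, giving 20.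

Further compounds
F1 | step 13 | (3R)-1-[4-(benzyloxy)phenyl]-3-[3,4-bis(benzyloxy)-2-(4,4,5,5-tetramethyl-1,3,2-dioxaborolan-2-yl)phenyl]-3-[(2R,3R,4R)-lower-unit chroman-6-yl]propan-1-one | O(Cc1ccccc1)c1ccc(cc1)[C@H]1Oc2c(cc([C@H](CC(=O)c3ccc(OCc4ccccc4)cc3)c3ccc(OCc4ccccc4)c(OCc4ccccc4)c3B3OC(C)(C)C(C)(C)O3)c(OCc3ccccc3)c2OCc2ccccc2)[C@@H](O[Si](C)(C)C(C)(C)C)[C@@H]1O[Si](C)(C)C(C)(C)C
F2 | step 13 | (3R)-1-[4-(benzyloxy)phenyl]-3-[3,4-bis(benzyloxy)-2-hydroxyphenyl]-3-[(2R,3R,4R)-lower-unit chroman-6-yl]propan-1-one | O(Cc1ccccc1)c1ccc(cc1)[C@H]1Oc2c(cc([C@H](CC(=O)c3ccc(OCc4ccccc4)cc3)c3ccc(OCc4ccccc4)c(OCc4ccccc4)c3O)c(OCc3ccccc3)c2OCc2ccccc2)[C@@H](O[Si](C)(C)C(C)(C)C)[C@@H]1O[Si](C)(C)C(C)(C)C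
F3 | step 12 | (R)-3-[(E)-3-[3,4-bis(benzyloxy)-2-bromophenyl]acryloyl]-4-phenyloxazolidin-2-one | O=C1OC[C@@H](c2ccccc2)N1C(=O)/C=C/c1ccc(OCc2ccccc2)c(OCc2ccccc2)c1Br
F4 | step 12 | [(2R,3R,4R)-7,8-bis(benzyloxy)-2-[4-(benzyloxy)phenyl]-3,4-bis(tert-butyldimethylsilyloxy)chroman-6-yl]magnesium bromide | O(Cc1ccccc1)c1ccc(cc1)[C@H]1Oc2c(cc([Mg]Br)c(OCc3ccccc3)c2OCc2ccccc2)[C@@H](O[Si](C)(C)C(C)(C)C)[C@@H]1O[Si](C)(C)C(C)(C)C
F5 | step 12 | (R)-3-[(3S)-3-[3,4-bis(benzyloxy)-2-bromophenyl]-3-[(2R,3R,4R)-lower-unit chroman-6-yl]propanoyl]-4-phenyloxazolidin-2-one | O(Cc1ccccc1)c1ccc(cc1)[C@H]1Oc2c(cc([C@H](CC(=O)N3C(=O)OC[C@H]3c3ccccc3)c3ccc(OCc4ccccc4)c(OCc4ccccc4)c3Br)c(OCc3ccccc3)c2OCc2ccccc2)[C@@H](O[Si](C)(C)C(C)(C)C)[C@@H]1O[Si](C)(C)C(C)(C)C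
F6 | step 12 | (3S)-3-[3,4-bis(benzyloxy)-2-bromophenyl]-N-methoxy-N-methyl-3-[(2R,3R,4R)-lower-unit chroman-6-yl]propanamide | O(Cc1ccccc1)c1ccc(cc1)[C@H]1Oc2c(cc([C@H](CC(=O)N(C)OC)c3ccc(OCc4ccccc4)c(OCc4ccccc4)c3Br)c(OCc3ccccc3)c2OCc2ccccc2)[C@@H](O[Si](C)(C)C(C)(C)C)[C@@H]1O[Si](C)(C)C(C)(C)C
F7 | step 14 | 2,3-epoxide of 18 (oxirane oxygen trans to the C4 aryl group) | O(Cc1ccccc1)c1ccc(cc1)[C@H]1Oc2c(cc([C@H]3c4ccc(OCc5ccccc5)c(OCc5ccccc5)c4O[C@@]5(c4ccc(OCc6ccccc6)cc4)[C@@H]3O5)c(OCc3ccccc3)c2OCc2ccccc2)[C@@H](O[Si](C)(C)C(C)(C)C)[C@@H]1O[Si](C)(C)C(C)(C)C
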